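Everything rests on reading the pyrrole ring as a latent lactam. The carbon of C2–Br is the amide carbonyl of an oxindole, and C3, which bears the formyl group, is its α-methylene. One Vilsmeier–Haack–Arnold reaction (DMF/POBr3) makes the C3–CHO carbon–carbon bond, exchanges the C2 oxygen for bromine and aromatises the five-membered ring. Its precursor is 5,6-dibromooxindole. The benzo-ring bromines at C5 and C6 are bought in place on a 1,2-dibromoarene. They are positioned relative to nitrogen by nitration, fluoride SNAr with malonate and reductive lactamisation, so electrophilic bromination of the heterocycle is avoided altogether. N-Methylation of the acidified N1–H finishes the synthesis.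

Key step: step 5

Remark: the target has no stereocentre and no stereogenic double bond, so it is achiral and the request for a single enantiomer has no bearing; only regiochemistry has to be controlled (arene C1–Br becomes indole C6–Br, C2–Br becomes C5–Br, C4 becomes C3a, C5 becomes C7a).
Remark: salts formed by mere proton transfer (malonate anion, anion of the arylmalonate, indolide) are treated as forms of the numbered parent compound and carry no number of their own.

Step 1
Reactants: 1 1,2-dibromo-4-fluorobenzene
Product: 2 1,2-dibromo-4-fluoro-5-nitrobenzene
Conditions: fuming HNO3 (1.2 equiv), conc. H2SO4, 0 °C to rt; ice quench, recrystallisation from EtOH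
Reagents that add atoms: nitric acid, O[N+](=O)[O-]
Why: Electrophilic aromatic nitration, in which fluorine is the strongest ortho/para director and its para position is blocked by bromine, so the nitronium ion should enter at C5, the only site ortho to F that is also para to a bromine and not squeezed between two halogens.

Step 2
Reactants: 2 1,2-dibromo-4-fluoro-5-nitrobenzene; 3 dimethyl malonate
Product: 4 dimethyl 2-(4,5-dibromo-2-nitrophenyl)malonate
Conditions: 3 (1.2 equiv), K2CO3 (2.5 equiv), DMSO, rt to 40 °C; cold dilute acid quench
Reagents that add atoms: dimethyl malonate, COC(=O)CC(=O)OC
Why: Nucleophilic aromatic substitution by addition–elimination through a Meisenheimer adduct, in which fluoride ortho to nitro leaves far faster than the bromide para to nitro (element effect F >> Br), and the acidic product is ionised by the excess carbonate, which makes the ring electron-rich and switches off a second substitution until the quench.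

Step 3
Reactants: 4 dimethyl 2-(4,5-dibromo-2-nitrophenyl)malonate
Product: 6 2-(4,5-dibromo-2-nitrophenyl)acetic acid, via arylmalonic acid 5 (not isolated)
Conditions: conc. H2SO4/H2O/AcOH (about 1:3:5 v/v), reflux
Reagents that add atoms: water, O
Why: Acid-catalysed ester hydrolysis (AAC2) followed by thermal decarboxylation of the malonic acid through its cyclic transition state, with sulfuric acid chosen so that no chloride is present to exchange with the nitro-activated bromine, while the acidic medium prevents loss of the second carboxyl group by way of a nitrobenzyl anion.

Step 4
Reactants: 6 2-(4,5-dibromo-2-nitrophenyl)acetic acid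
Product: 8 5,6-dibromoindolin-2-one (5,6-dibromooxindole), via amino acid 7 (not isolated)
Conditions: Fe powder (5 equiv), AcOH, 90–100 °C; hot filtration through Celite, precipitation with water
Reagents that add atoms: none
Why: Béchamp-type dissolving-metal reduction of the nitro group, which leaves aryl C–Br bonds intact where palladium hydrogenation would not, followed by spontaneous 5-exo-trig lactamisation of the new aniline nitrogen onto the neighbouring carboxyl group in hot acetic acid.

Step 5
Reactants: 8 5,6-dibromoindolin-2-one; 9 N,N-dimethylformamide; 10 phosphorus oxybromide
Product: 14 2,5,6-tribromo-1H-indole-3-carbaldehyde, via bromoiminium salt 11 (not isolated), via aminomethylene lactam 12 (not isolated), via indolyl iminium bromide 13 (not isolated)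
Conditions: 9 (3.5 equiv) + 10 (3 equiv), CHCl3 (ethanol-free), 0 °C, 30 min; add 8, reflux; then ice/aq NaHCO3, rt
Reagents that add atoms: N,N-dimethylformamide, CN(C)C=O (formyl C–H); phosphorus oxybromide, O=P(Br)(Br)Br (C2 bromine); water, O (aldehyde oxygen)
Why: Amide 9 and oxybromide 10 combine to the bromoiminium salt 11, which is captured by the enol carbon C3 of lactam 8 and loses HBr to give the push–pull enaminone 12. The electron-rich lactam oxygen of 12 is then phosphorylated (or activated by more 11) and displaced by bromide at C2 through addition–elimination, so the five-membered ring becomes an aromatic pyrrole in salt 13, which bicarbonate water hydrolyses to aldehyde 14. The closest known reaction type is the Vilsmeier–Haack–Arnold haloformylation of enolisable carbonyl compounds, established for oxindoles with POCl3/DMF (2-chloro series) and POBr3/DMF (2-bromo series). No ring is closed and no stereocentre is created, since the step only aromatises the ring made in step 4 and erases the E/Z geometry of 12. The selectivity needed, formyl at C3 only and bromine at C2 only, is built into the substrate: C3 is its sole nucleophilic carbon, the doubly brominated benzo ring is too deactivated to be formylated, and bromine arrives by replacing oxygen and not by electrophilic attack. Bromide as the only ionic halide excludes C2–Cl, three equivalents of reagent drive 12 on to 13, and bicarbonate in place of hydroxide protects the activated C2–Br from hydrolysis.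

Step 6
Reactants: 14 2,5,6-tribromo-1H-indole-3-carbaldehyde; 15 iodomethane
Product: 16 2,5,6-tribromo-1-methyl-1H-indole-3-carbaldehyde (target)
Conditions: K2CO3 (1.5 equiv), 15 (1.3 equiv), dry amine-free DMF (solvent), 0 °C to rt
Reagents that add atoms: iodomethane, CI
Why: SN2 N-alkylation of an indole whose N–H is acidified enough by the 3-formyl and bromo substituents for carbonate to suffice, with C-alkylation impossible because C2 and C3 are both substituted, and with the low temperature and short contact time keeping the activated C2–Br safe from nucleophiles.

Compound list
1 | 1,2-dibromo-4-fluorobenzene | Fc1ccc(Br)c(Br)c1 | starting material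
2 | 1,2-dibromo-4-fluoro-5-nitrobenzene | O=[N+]([O-])c1cc(Br)c(Br)cc1F | intermediate
3 | dimethyl malonate | COC(=O)CC(=O)OC | starting material
4 | dimethyl 2-(4,5-dibromo-2-nitrophenyl)malonate | COC(=O)C(C(=O)OC)c1cc(Br)c(Br)cc1[N+](=O)[O-] | intermediate
5 | 2-(4,5-dibromo-2-nitrophenyl)malonic acid | OC(=O)C(C(=O)O)c1cc(Br)c(Br)cc1[N+](=O)[O-] | intermediate (not isolated)
6 | 2-(4,5-dibromo-2-nitrophenyl)acetic acid | OC(=O)Cc1cc(Br)c(Br)cc1[N+](=O)[O-] | intermediate
7 | 2-(2-amino-4,5-dibromophenyl)acetic acid | Nc1cc(Br)c(Br)cc1CC(=O)O | intermediate (not isolated)
8 | 5,6-dibromoindolin-2-one | O=C1Cc2cc(Br)c(Br)cc2N1 | intermediate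
9 | N,N-dimethylformamide | CN(C)C=O | starting material
10 | phosphorus oxybromide | O=P(Br)(Br)Br | starting material
11 | (bromomethylidene)dimethyliminium bromide | C[N+](C)=CBr.[Br-] | intermediate (not isolated)
12 | 5,6-dibromo-3-[(dimethylamino)methylidene]indolin-2-one (E/Z undefined, geometry erased on aromatisation) | CN(C)C=C1C(=O)Nc2cc(Br)c(Br)cc21 | intermediate (not isolated)
13 | N-methyl-N-[(2,5,6-tribromo-1H-indol-3-yl)methylidene]methanaminium bromide | C[N+](C)=Cc1c(Br)[nH]c2cc(Br)c(Br)cc12.[Br-] | intermediate (not isolated)
14 | 2,5,6-tribromo-1H-indole-3-carbaldehyde | O=Cc1c(Br)[nH]c2cc(Br)c(Br)cc12 | intermediate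
15 | iodomethane | CI | starting material
16 | 2,5,6-tribromo-1-methyl-1H-indole-3-carbaldehyde (achiral) | Cn1c(Br)c(C=O)c2cc(Br)c(Br)cc21 | target

Total step count: 6
Longest linear sequence: 6 steps (1 to 16)

Steps most likely to fail

Step 5. The cascade may stall after the condensation at C3, because the carbonyl of the sparingly soluble push–pull lactam is slow to exchange for bromide. The activated C2–Br may also be lost by hydrolysis during the quench. The fallback sets out from 8 and comes back at 14, and it makes the two bonds separately and in the opposite order. Lactam 8 alone is deoxybrominated with POBr3 (1,2-dichloroethane, reflux, then imidazole). This is the known conversion of oxindoles into 2-bromoindoles, and it activates a plain amide rather than a vinylogous urea. It should give 2,5,6-tribromo-1H-indole F1. An ordinary Vilsmeier–Haack formylation of the free C3 of F1 follows, with a small excess of preformed 11 at 0 °C to rt. It passes through 13 and should give 14 after bicarbonate hydrolysis.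

Step 1. Regiocontrol may erode through attack between F and Br or ortho to bromine. Ipso attack para to fluorine may expel bromine, and the isomers may resist separation by crystallisation. The fallback sets out from 1 and comes back at 2, and it replaces electronic control by steric control. Iridium-catalysed C–H borylation ([Ir(OMe)(cod)]2, dtbpy, B2pin2, THF, 60–80 °C) tolerates aryl bromides and avoids every C–H ortho to bromine. Only the position next to the small fluorine remains, which should give 2-(4,5-dibromo-2-fluorophenyl)-4,4,5,5-tetramethyl-1,3,2-dioxaborolane F2. Ipso-nitration of the boronic ester (Fe(NO3)3·9H2O, hexafluoroisopropanol, warm) then puts the nitro group exactly where boron stood, giving 2.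

Step 4. The reduction may halt at the hydroxylamine stage, with cyclisation to an N-hydroxy lactam. The poorly soluble product may also be held back in the iron residues. The fallback sets out from 4 and comes back at 8. It reduces catalytically and closes the ring before decarboxylation.
- Diester 4 is hydrogenated over sulfided Pt/C (H2, 3–5 bar, EtOAc/THF, rt to 40 °C), the poisoned catalyst used for halonitroarenes. This should give dimethyl 2-(2-amino-4,5-dibromophenyl)malonate F3.
- On warming with a trace of AcOH, F3 closes onto one ester to give methyl 5,6-dibromo-2-oxoindoline-3-carboxylate F4 (racemic and readily enolised, so its C3 configuration is irrelevant).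
- Aqueous H2SO4/AcOH at reflux hydrolyses F4 to 5,6-dibromo-2-oxoindoline-3-carboxylic acid F5. This acid, activated by the β-carbonyl, decarboxylates in the same pot to 8.

Further compounds
F1 | step 5 | 2,5,6-tribromo-1H-indole | Brc1cc2cc(Br)c(Br)cc2[nH]1
F2 | step 1 | 2-(4,5-dibromo-2-fluorophenyl)-4,4,5,5-tetramethyl-1,3,2-dioxaborolane | CC1(C)OB(OC1(C)C)c1cc(Br)c(Br)cc1F
F3 | step 4 | dimethyl 2-(2-amino-4,5-dibromophenyl)malonate | COC(=O)C(C(=O)OC)c1cc(Br)c(Br)cc1N
F4 | step 4 | methyl 5,6-dibromo-2-oxoindoline-3-carboxylate (racemic) | COC(=O)C1C(=O)Nc2cc(Br)c(Br)cc21
F5 | step 4 | 5,6-dibromo-2-oxoindoline-3-carboxylic acid (racemic) | OC(=O)C1C(=O)Nc2cc(Br)c(Br)cc21
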